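## Structural features

The target is a 2,3,4-trisubstituted tetrahydrofuran (ring A: O1, C2, C3, C4, C5). C2 carries a 4-hydroxyphenyl group (ring B), C3 carries the acetoxymethyl carbon C3a, and C4 carries the exocyclic carbon C4a, which bears an acetate and a 4-methoxyphenyl group (ring C). These atom labels are kept for every intermediate; in the six-membered compounds the ring runs O1–C2–C3–C4a–C4–C5, so C4a, C4 and C5 are positions 4, 5 and 6 of the pyran names. Four stereocentres are contiguous: C2 (R), C3 (S), C4 (R) and C4a (S). The ring substituents alternate faces (2,3-trans, 3,4-trans), and C4a lies outside the ring, where ring conformation gives little guidance. Three functions are fragile: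
- the free phenol para to the benzylic ether carbon C2, where acid or strong base can open C2–O1 through a quinone-methide-like species and scramble C2;
- the C4a acetate, which is benzylic and para-methoxy-activated and so ionises, eliminates or hydrogenolyses easily;
- the two aliphatic acetates, which must survive while the phenol is left free.

The real difficulty is the exocyclic centre C4a set against the all-trans ring, plus an endgame that keeps both activated benzylic C–O bonds away from acid. The key step exploits the fact that ring A with an aryl ketone at C4a is the contracted form of a 3,6-dihydro-2H-pyran in which C4a is an alkene carbon. Moving C3 from C4a to C4 forms C3–C4, shrinks the ring and leaves C4a as a carbonyl group.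

## Logic of the disconnections

18 is traced to 17 by re-acylating the phenol oxygen (the aryl O–acetyl bond is the one cut forward). The two aliphatic acetates cannot be put on selectively beside a free phenol, but an aryl acetate solvolyses far faster than alkyl acetates. 17 comes from 16 by cutting all three O–acetyl bonds, and 16 from 15 by restoring both O–Si bonds. The gain is that the three hydroxyls never need to be told apart; the demand is that the last solvolysis stops at the phenolic ester under near-neutral conditions.

15 is traced to 14 by removing the C4a–H bond. Taking C4a to the ketone level deletes one stereocentre and makes C4 epimerisable, so the all-trans ring can be reached under thermodynamic control. The forward hydride addition must choose one carbonyl face and must avoid base, because 14 is a β-alkoxy ketone.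

14 is traced to 12 (through 13) by cutting C3–C4 and rejoining C3 to C4a. This turns the ring into a six-membered cyclic aryl alkene with only two stereocentres (C2, C3). The forward step must put the electrophile on C4 and methanol on C4a, and the ring carbon must migrate in preference to the anisyl group. It also releases one equivalent of TsOH in methanol. For that reason the primary hydroxyl of 12 is carried as a tert-butyldiphenylsilyl ether, not a tert-butyldimethylsilyl ether, and the phenol as its triisopropylsilyl ether. A free C3a hydroxyl next to the C4a ketone could also trap the 3,4-cis isomer as a bicyclic ketal.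

12 is traced to 10 and 11 by cutting the C4a–aryl bond. The cut is convergent and the alkene position is fixed by the triflate. The demand is an enol triflate with the double bond between C4a and C4 only.

10 is traced to 8 (through 9) by cutting the C4a O–S bond and the C5–H bond. Conjugate hydride addition to the enone generates the enolate on the side away from C3, which deprotonation of a saturated ketone could not guarantee. The enolate must be trapped cold before it expels O1 or equilibrates.

8 is traced to 7 by cutting the O–Si bond, and 7 to 5 (through 6) by cutting C3–C3a. A one-carbon electrophile on the α′-enolate installs C3a, and the C2 aryl group directs it to the opposite face. The demand is a kinetic enolate that does not ring-open.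

5 is traced to 2 and 3 (through 4) by cutting C2–C3 and O1–C5. This is a catalytic asymmetric hetero-Diels–Alder disconnection that sets C2, the only centre needing absolute control. 2 is traced to 1 by cutting the aryl O–Si bond.

## Other disconnections considered

Alternative 1: The cut removes C5 (bonds O1–C5 and C4–C5) and the C4a–O bond, leaving the homoallylic alcohol A1. Forward, BF3·OEt2 in acetic acid would condense A1 with formaldehyde A2 to an oxocarbenium ion on O1. The E-styrene would attack it through C4, and acetate would quench the benzylic cation at C4a to give A3, the phenol silyl ether of 18.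
- In favour: three bonds and two stereocentres (C4, C4a) form in one operation, the C4a acetate arrives in its final form, and A3 is one desilylation from 18. On step count this plan is clearly better than the chosen one. For the 3,4-trans relationship it is the equal of the chosen plan, since an envelope transition state with pseudo-equatorial substituents should deliver it.
- Against: the cation at C4a is a free, anisyl-stabilised benzylic cation, so the face of acetate capture rests on a weak conformational preference, and the benzylic acetate can re-ionise under BF3. The C2 carbinol is benzylic and para-oxygenated; under a strong Lewis acid it can ionise, or the oxocarbenium ion can undergo 2-oxonia-Cope rearrangement, and either erodes C2 and C3.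
- Comparison: both plans pass through an anisyl-stabilised cation at C4a, but in the chosen plan that carbon ends as a carbonyl, so no stereochemical information rides on the cation, and C4a is set later under reagent control.

Alternative 2: The cut is C2–C3. The precursor is the α-diazo ester A4, a 4-silyloxybenzyl ether that already holds C4 and C4a. Forward, Rh2(S-PTTL)4 would generate the divalent-rhodium carbenoid at C3, which inserts into the benzylic ether C–H bond at C2 (1,5-insertion) to give the ester A5.
- In favour: the C2–H bond is activated by the ether oxygen and the electron-rich arene, and five-membered insertion is the normal mode. C4 and C4a are made beforehand by acyclic chemistry, so on the exocyclic centre this plan is better than the chosen one.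
- Against: the carbenoid has a hydrogen on C4, and 1,2-hydride shift to the unsaturated ester is the classical competitor. The catalyst must override the bias of two existing centres. Insertions of this type tend to give the 2,3-cis ester, so C3 would need epimerisation (equal to the C4 equilibration of the chosen plan). C3a arrives as an ester that must be reduced.
- Comparison: the endgame is about four steps (equal), and the route to A4 is about as long as the route to 12, so step economy is about equal. The chosen plan relies on a stereoelectronically defined 1,2-shift; this one relies on catalyst discrimination between insertion and hydride shift.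

Alternative 3: The cuts are O1–C5 and C3–C4. The pieces are the epoxy carbinol A6 and the aryl vinyl ketone A7. PMe3-catalysed oxa-Michael addition would give the β-alkoxy ketone A8. LiN(SiMe3)2 would then form the ketone enolate, whose C4 opens the epoxide at its internal carbon C3 (5-exo-tet, inversion at C3). Acetylation of the released C3a alkoxide in the quench would give A9.
- In favour: it is fully convergent. C2 and C3 come from a titanium–tartrate epoxidation, so on absolute control it is equal or better. Inversion at C3 makes 2,3-trans stereospecific. A9 already carries the C3a acetate, so its endgame is one step shorter than from 14 (better).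
- Against: the enolate of A8 is a β-alkoxy ketone enolate and can expel the C2 alkoxide (retro-oxa-Michael) faster than it alkylates a hindered internal epoxide carbon. The oxa-Michael addition is reversible, the vinyl ketone polymerises, and the epoxy alkoxide can undergo Payne-type migration.
- Comparison: A9 and 14 pose the same C4 equilibration and C4a reduction questions (equal). This plan is shorter on paper, but its key step asks an unstable intermediate to do a slow intermolecular-type alkylation, whereas the chosen key step is a shift inside a preformed ring.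

Key step: step 7

Remark: the (R)-configured ligand in step 2 is assumed to steer the diene to the Re face of 2 (giving 2R); if the sense of induction is the reverse, the (S)-ligand is used and nothing else changes.

Remark: the all-trans ring corresponds to (2R,3S,4R) with (S) at C4a; 14 has the same ring descriptors and 12 is (2R,3S), so no configuration needs correcting, and the only change to the precursor design is the more acid-stable primary silyl ether.

## Route

Step 1
Reactants: 1 4-hydroxybenzaldehyde
Product: 2 4-(triisopropylsilyloxy)benzaldehyde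
Conditions: TIPSCl, imidazole, DMF, 0 °C → rt
Reagents that add atoms: chlorotri(propan-2-yl)silane (TIPSCl), CC(C)[Si](Cl)(C(C)C)C(C)C
Why: Imidazole-promoted silylation of a phenol; the aryl triisopropylsilyl ether should withstand amide base, borohydride, aqueous phosphate and the brief TsOH exposure of step 7, yet falls to fluoride at the end.

Step 2
Reactants: 2 4-(triisopropylsilyloxy)benzaldehyde; 3 (E)-1-methoxy-3-(trimethylsilyloxy)buta-1,3-diene
Product: 5 (2R)-2-[4-(triisopropylsilyloxy)phenyl]-2,3-dihydro-4H-pyran-4-one, via silylated aldol adduct 4 (not isolated)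
Conditions: Ti(OiPr)4 (10 mol%), (R)-H8-BINOL (11 mol%), 4 Å MS, toluene, 0 °C; then CF3CO2H, CH2Cl2, 0 °C
Reagents that add atoms: none
Why: Catalytic asymmetric hetero-Diels–Alder reaction in its Mukaiyama-aldol/cyclisation form: the tetravalent titanium complex of (R)-5,5′,6,6′,7,7′,8,8′-octahydro-1,1′-bi-2-naphthol activates the aldehyde, the diene terminus adds to the Re face to form C2–C3 (adduct 4), and acid closes O1–C5 with loss of Me3SiOMe. C2 (R) is set by the catalyst and every later centre is relayed from it.

Step 3
Reactants: 5 (2R)-2-[4-(triisopropylsilyloxy)phenyl]-2,3-dihydro-4H-pyran-4-one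
Product: 7 (2R,3S)-3-(hydroxymethyl)-2-[4-(triisopropylsilyloxy)phenyl]-2,3-dihydro-4H-pyran-4-one, via lithium dienolate 6 (not isolated)
Conditions: LiN(iPr)2, THF, −78 °C; CH2O (monomeric, from cracked paraformaldehyde), −78 °C; AcOH, −78 °C
Reagents that add atoms: formaldehyde, C=O; lithium diisopropylamide, [Li+].CC(C)[N-]C(C)C (lithium of 6 only)
Why: Kinetic deprotonation at C3, the only enolisable position, gives the cross-conjugated dienolate 6, and its aldol addition to formaldehyde forms C3–C3a. The electrophile approaches anti to the C2 aryl group, so C3 is set trans (S) by substrate control, which is also the thermodynamically preferred arrangement; the cold acetic acid quench limits retro-aldol reaction and dehydration.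

Step 4
Reactants: 7 (2R,3S)-3-(hydroxymethyl)-2-[4-(triisopropylsilyloxy)phenyl]-2,3-dihydro-4H-pyran-4-one
Product: 8 (2R,3S)-3-[(tert-butyldiphenylsilyloxy)methyl]-2-[4-(triisopropylsilyloxy)phenyl]-2,3-dihydro-4H-pyran-4-one
Conditions: TBDPSCl, imidazole, DMF, 0 °C
Reagents that add atoms: tert-butyl(chloro)diphenylsilane (TBDPSCl), CC(C)(C)[Si](Cl)(c1ccccc1)c1ccccc1
Why: Imidazole-promoted silylation of the primary alcohol under conditions too mild to eliminate the β-oxygenated ketone. The tert-butyldiphenylsilyl ether is chosen because it should survive TsOH in methanol in step 7 and keeps the C3a oxygen from forming a cyclic ketal with the C4a ketone.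

Step 5
Reactants: 8 (2R,3S)-3-[(tert-butyldiphenylsilyloxy)methyl]-2-[4-(triisopropylsilyloxy)phenyl]-2,3-dihydro-4H-pyran-4-one
Product: 10 (2R,3S)-3-[(tert-butyldiphenylsilyloxy)methyl]-2-[4-(triisopropylsilyloxy)phenyl]-3,6-dihydro-2H-pyran-4-yl trifluoromethanesulfonate, via lithium enolate 9 (not isolated)
Conditions: LiBH(sec-Bu)3, THF, −78 °C; then N-(5-chloropyridin-2-yl)bis(trifluoromethanesulfonyl)imide, −78 → 0 °C
Reagents that add atoms: N-(5-chloropyridin-2-yl)-1,1,1-trifluoro-N-(trifluoromethylsulfonyl)methanesulfonamide, O=S(=O)(N(c1ccc(Cl)cn1)S(=O)(=O)C(F)(F)F)C(F)(F)F; lithium tri-sec-butylborohydride, [Li+].CCC(C)[BH-](C(C)CC)C(C)CC (lithium of 9 only)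
Why: Conjugate reduction of the vinylogous ester delivers hydride to C5 and gives enolate 9 regiospecifically between C4a and C4. O-sulfonylation at −78 °C (enolate trapping as the enol triflate) fixes the double bond there before the enolate can expel O1 or equilibrate towards C3; no stereocentre is made and C3 is untouched.

Step 6
Reactants: 10 (2R,3S)-3-[(tert-butyldiphenylsilyloxy)methyl]-2-[4-(triisopropylsilyloxy)phenyl]-3,6-dihydro-2H-pyran-4-yl trifluoromethanesulfonate; 11 4-methoxyphenylboronic acid
Product: 12 (2R,3S)-3-[(tert-butyldiphenylsilyloxy)methyl]-4-(4-methoxyphenyl)-2-[4-(triisopropylsilyloxy)phenyl]-3,6-dihydro-2H-pyran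
Conditions: Pd(PPh3)4 (5 mol%), K3PO4, 1,4-dioxane/H2O, 60 °C
Reagents that add atoms: none
Why: Suzuki–Miyaura coupling of an alkenyl triflate with an arylboronic acid under zerovalent palladium catalysis forms the C4a–aryl bond without moving the double bond. Both silyl ethers should tolerate aqueous phosphate at this temperature.

Step 7
Reactants: 12 (2R,3S)-3-[(tert-butyldiphenylsilyloxy)methyl]-4-(4-methoxyphenyl)-2-[4-(triisopropylsilyloxy)phenyl]-3,6-dihydro-2H-pyran
Product: 14 (2R,3S,4R)-3-[(tert-butyldiphenylsilyloxy)methyl]-4-(4-methoxybenzoyl)-2-[4-(triisopropylsilyloxy)phenyl]tetrahydrofuran, via dimethyl ketal 13 (not isolated)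
Conditions: PhI(OH)OTs (1.2 equiv), MeOH/CH2Cl2 (4:1), −20 → 0 °C; then 1 M aq. HCl, THF, rt
Reagents that add atoms: methanol, CO (the two methoxy groups of 13); water, O (the carbonyl oxygen of 14)
Why: In methanol the trivalent iodine reagent adds as an electrophile to the anisyl alkene at C4, the only position that leaves an anisyl-stabilised cation at C4a, and methanol captures C4a anti to iodine. In the chair of this anti adduct that has the C4–I bond equatorial, the ring bond C3–C4a is antiperiplanar to C4–I, whereas the anisyl group is gauche to it in both chairs; C3 therefore shifts from C4a to C4 as iodobenzene departs, and the resulting methoxy- and anisyl-stabilised oxocarbenium ion is trapped as ketal 13 and hydrolysed to 14. The closest known reaction type is the oxidative ring contraction of cyclic aryl alkenes by trivalent iodine or trivalent thallium (1,2-dihydronaphthalenes to indanes), a semipinacol-type Wagner–Meerwein shift. Ring A is not closed from a chain: it arises by contraction of the six-membered ring through a three-centre migration transition state, C3 moving with retention and displacing iodine from C4 with inversion. C4 is the one new stereocentre; iodine should add to the face opposite the C3 substituent, so inversion gives 3,4-trans directly, and because C4 is α to the ketone, acid-mediated enolisation in the work-up should converge any cis isomer on the all-trans compound. The step needs ring-carbon migration to beat anisyl migration and simple 1,2-dimethoxylation, which the anti-addition geometry and the strongly stabilised oxocarbenium ion secure, and it needs the alkene to react before either aryl ether, which its higher nucleophilicity secures. The aryl triisopropylsilyl and primary tert-butyldiphenylsilyl ethers should tolerate the TsOH released; base is avoided throughout because the enolate of 14 could expel O1 from C5.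

Step 8
Reactants: 14 (2R,3S,4R)-3-[(tert-butyldiphenylsilyloxy)methyl]-4-(4-methoxybenzoyl)-2-[4-(triisopropylsilyloxy)phenyl]tetrahydrofuran
Product: 15 (S)-{(3R,4S,5R)-4-[(tert-butyldiphenylsilyloxy)methyl]-5-[4-(triisopropylsilyloxy)phenyl]tetrahydrofuran-3-yl}(4-methoxyphenyl)methanol
Conditions: 2-methyl-CBS-oxazaborolidine (0.5 equiv; the enantiomer that furnishes the (S)-carbinol), BH3·SMe2, THF, −20 °C; MeOH quench
Reagents that add atoms: none
Why: Corey–Bakshi–Shibata reduction: the oxazaborolidine–borane complex of the required handedness, treating the aryl group as the large substituent, delivers hydride to the Re face of the C4a carbonyl and gives the (S)-carbinol. This is also the Felkin–Anh face (attack anti to the branched ring carbon C3, past the C4 hydrogen), so reagent and substrate control reinforce each other, and the neutral conditions avoid enolisation of the β-alkoxy ketone.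

Step 9
Reactants: 15 (S)-{(3R,4S,5R)-4-[(tert-butyldiphenylsilyloxy)methyl]-5-[4-(triisopropylsilyloxy)phenyl]tetrahydrofuran-3-yl}(4-methoxyphenyl)methanol
Product: 16 4-{(2R,3S,4R)-4-[(S)-hydroxy(4-methoxyphenyl)methyl]-3-(hydroxymethyl)tetrahydrofuran-2-yl}phenol
Conditions: Bu4NF, AcOH, THF, 0 °C → rt
Reagents that add atoms: none
Why: Fluoride-induced cleavage of both silyl ethers, driven by Si–F bond formation. Acetic acid buffers the phenoxide so that C2–O1 is not opened through a quinone methide, and no strong acid reaches the anisyl carbinol.

Step 10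
Reactants: 16 4-{(2R,3S,4R)-4-[(S)-hydroxy(4-methoxyphenyl)methyl]-3-(hydroxymethyl)tetrahydrofuran-2-yl}phenol
Product: 17 4-{(2R,3S,4R)-4-[(S)-acetoxy(4-methoxyphenyl)methyl]-3-(acetoxymethyl)tetrahydrofuran-2-yl}phenyl acetate
Conditions: Ac2O, pyridine, DMAP (cat.), CH2Cl2, 0 °C → rt
Reagents that add atoms: acetic anhydride, CC(=O)OC(C)=O
Why: Exhaustive DMAP-catalysed acetylation of both alcohols and the phenol; complete acylation removes any need to differentiate the three hydroxyls, and the basic medium does not ionise the benzylic centre.

Step 11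
Reactants: 17 4-{(2R,3S,4R)-4-[(S)-acetoxy(4-methoxyphenyl)methyl]-3-(acetoxymethyl)tetrahydrofuran-2-yl}phenyl acetate
Product: 18 [(2R,3S,4R)-4-[(S)-acetoxy(4-methoxyphenyl)methyl]-2-(4-hydroxyphenyl)tetrahydrofuran-3-yl]methyl acetate
Conditions: NH4OAc, MeOH/H2O (4:1), rt
Reagents that add atoms: none
Why: Chemoselective solvolysis of the aryl acetate: phenoxide is a far better leaving group than an alkoxide, so near-neutral ammonium acetate in aqueous methanol should remove only the phenolic acetyl group. Neither C2 nor the C4a acetate meets acid or strong base.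

## Compound list

1 | 4-hydroxybenzaldehyde | O=Cc1ccc(O)cc1 | starting material
2 | 4-(triisopropylsilyloxy)benzaldehyde | O=Cc1ccc(O[Si](C(C)C)(C(C)C)C(C)C)cc1 | intermediate
3 | (E)-1-methoxy-3-(trimethylsilyloxy)buta-1,3-diene | CO/C=C/C(=C)O[Si](C)(C)C | starting material
4 | (1E,5R)-1-methoxy-5-[4-(triisopropylsilyloxy)phenyl]-5-(trimethylsilyloxy)pent-1-en-3-one (not isolated) | CO/C=C/C(=O)C[C@@H](O[Si](C)(C)C)c1ccc(O[Si](C(C)C)(C(C)C)C(C)C)cc1 | intermediate
5 | (2R)-2-[4-(triisopropylsilyloxy)phenyl]-2,3-dihydro-4H-pyran-4-one | O=C1C=CO[C@@H](c2ccc(O[Si](C(C)C)(C(C)C)C(C)C)cc2)C1 | intermediate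
6 | lithium (2R)-2-[4-(triisopropylsilyloxy)phenyl]-2H-pyran-4-olate (not isolated) | [Li]OC1=C[C@H](c2ccc(O[Si](C(C)C)(C(C)C)C(C)C)cc2)OC=C1 | intermediate
7 | (2R,3S)-3-(hydroxymethyl)-2-[4-(triisopropylsilyloxy)phenyl]-2,3-dihydro-4H-pyran-4-one | O=C1C=CO[C@@H](c2ccc(O[Si](C(C)C)(C(C)C)C(C)C)cc2)[C@@H]1CO | intermediate
8 | (2R,3S)-3-[(tert-butyldiphenylsilyloxy)methyl]-2-[4-(triisopropylsilyloxy)phenyl]-2,3-dihydro-4H-pyran-4-one | O=C1C=CO[C@@H](c2ccc(O[Si](C(C)C)(C(C)C)C(C)C)cc2)[C@@H]1CO[Si](c3ccccc3)(c4ccccc4)C(C)(C)C | intermediate
9 | lithium (2R,3S)-3-[(tert-butyldiphenylsilyloxy)methyl]-2-[4-(triisopropylsilyloxy)phenyl]-3,6-dihydro-2H-pyran-4-olate (not isolated) | [Li]OC1=CCO[C@@H](c2ccc(O[Si](C(C)C)(C(C)C)C(C)C)cc2)[C@@H]1CO[Si](c3ccccc3)(c4ccccc4)C(C)(C)C | intermediate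
10 | (2R,3S)-3-[(tert-butyldiphenylsilyloxy)methyl]-2-[4-(triisopropylsilyloxy)phenyl]-3,6-dihydro-2H-pyran-4-yl trifluoromethanesulfonate | O=S(=O)(OC1=CCO[C@@H](c2ccc(O[Si](C(C)C)(C(C)C)C(C)C)cc2)[C@@H]1CO[Si](c3ccccc3)(c4ccccc4)C(C)(C)C)C(F)(F)F | intermediate
11 | 4-methoxyphenylboronic acid | COc1ccc(B(O)O)cc1 | starting material
12 | (2R,3S)-3-[(tert-butyldiphenylsilyloxy)methyl]-4-(4-methoxyphenyl)-2-[4-(triisopropylsilyloxy)phenyl]-3,6-dihydro-2H-pyran | COc1ccc(C2=CCO[C@@H](c3ccc(O[Si](C(C)C)(C(C)C)C(C)C)cc3)[C@@H]2CO[Si](c4ccccc4)(c5ccccc5)C(C)(C)C)cc1 | intermediate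
13 | (2R,3S,4R)-3-[(tert-butyldiphenylsilyloxy)methyl]-4-[dimethoxy(4-methoxyphenyl)methyl]-2-[4-(triisopropylsilyloxy)phenyl]tetrahydrofuran (not isolated) | COc1ccc(C(OC)(OC)[C@H]2CO[C@@H](c3ccc(O[Si](C(C)C)(C(C)C)C(C)C)cc3)[C@@H]2CO[Si](c4ccccc4)(c5ccccc5)C(C)(C)C)cc1 | intermediate
14 | (2R,3S,4R)-3-[(tert-butyldiphenylsilyloxy)methyl]-4-(4-methoxybenzoyl)-2-[4-(triisopropylsilyloxy)phenyl]tetrahydrofuran (all-trans) | COc1ccc(C(=O)[C@H]2CO[C@@H](c3ccc(O[Si](C(C)C)(C(C)C)C(C)C)cc3)[C@@H]2CO[Si](c4ccccc4)(c5ccccc5)C(C)(C)C)cc1 | intermediate
15 | (S)-{(3R,4S,5R)-4-[(tert-butyldiphenylsilyloxy)methyl]-5-[4-(triisopropylsilyloxy)phenyl]tetrahydrofuran-3-yl}(4-methoxyphenyl)methanol | COc1ccc([C@@H](O)[C@H]2CO[C@@H](c3ccc(O[Si](C(C)C)(C(C)C)C(C)C)cc3)[C@@H]2CO[Si](c4ccccc4)(c5ccccc5)C(C)(C)C)cc1 | intermediate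
16 | 4-{(2R,3S,4R)-4-[(S)-hydroxy(4-methoxyphenyl)methyl]-3-(hydroxymethyl)tetrahydrofuran-2-yl}phenol | COc1ccc([C@@H](O)[C@H]2CO[C@@H](c3ccc(O)cc3)[C@@H]2CO)cc1 | intermediate
17 | 4-{(2R,3S,4R)-4-[(S)-acetoxy(4-methoxyphenyl)methyl]-3-(acetoxymethyl)tetrahydrofuran-2-yl}phenyl acetate | COc1ccc([C@@H](OC(C)=O)[C@H]2CO[C@@H](c3ccc(OC(C)=O)cc3)[C@@H]2COC(C)=O)cc1 | intermediate
18 | [(2R,3S,4R)-4-[(S)-acetoxy(4-methoxyphenyl)methyl]-2-(4-hydroxyphenyl)tetrahydrofuran-3-yl]methyl acetate | COc1ccc([C@@H](OC(C)=O)[C@H]2CO[C@@H](c3ccc(O)cc3)[C@@H]2COC(C)=O)cc1 | target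

## Step count and least certain steps

Total steps: 11. Longest linear sequence: 11 steps (1 to 18); 3 and 11 are bought and enter in steps 2 and 6.

**Step 7 (key step).** The most likely failure is diversion of the iodine adduct: 1,2-shift of the anisyl group from a non-chair conformer, or plain substitution of iodine by methanol, in place of ring-carbon migration. The TsOH released could also ionise the C2–O1 bond or loosen a silyl ether if the reaction is slow.
Fallback, from 12 back to 14: dihydroxylation with OsO4 (cat.) and N-methylmorpholine N-oxide on the face opposite the C3 substituent should give the cis-diol (2R,3S,4S,5S)-3-[(tert-butyldiphenylsilyloxy)methyl]-4-(4-methoxyphenyl)-2-[4-(triisopropylsilyloxy)phenyl]tetrahydro-2H-pyran-4,5-diol F1. MsCl and Et3N should sulfonylate only the secondary hydroxyl on C4 to give the monomethanesulfonate F2. Et3Al in CH2Cl2 at low temperature should then trigger a semipinacol rearrangement in which the C3–C4a bond, anti to the equatorial sulfonate, migrates to C4 with inversion and gives 14 directly.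

**Step 3.** The dienolate can ring-open by β-elimination (O1 leaves C2 as a vinylogous carboxylate), formaldehyde can add more than once, and the aldol can dehydrate to the exocyclic enone.
Fallback, from 5 back to 7: soft enolisation with Me3SiOTf and Et3N should give the silyl dienol ether (R)-trimethyl{[2-(4-(triisopropylsilyloxy)phenyl)-2H-pyran-4-yl]oxy}silane F3. A Mukaiyama-type hydroxymethylation with aqueous formaldehyde and Yb(OTf)3 in THF/H2O, with no free lithium enolate, should then give 7.

**Step 5.** The β-alkoxy enolate may fragment by retro-oxa-Michael loss of O1 from C5, or equilibrate to the C3 side (loss of silanolate, erosion of C3) before it is sulfonylated; some 1,2-reduction is also possible.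
Fallback, from 8 back to 12, bypassing steps 5 and 6 and not using 11: 1,2-addition of 4-MeOC6H4MgBr with CeCl3 to the vinylogous ester carbonyl should give the tertiary allylic alcohol (2R,3S)-3-[(tert-butyldiphenylsilyloxy)methyl]-4-(4-methoxyphenyl)-2-[4-(triisopropylsilyloxy)phenyl]-3,4-dihydro-2H-pyran-4-ol F4. A Ferrier-type ionic reduction with Et3SiH and CF3CO2H at −78 °C should ionise it to the anisyl-stabilised allylic oxocarbenium ion, which takes hydride at C5 and gives 12.

**Step 8.** Facial selectivity may be poor, because both α-substituents of the ketone are ring carbons of similar size and a hindered, electron-rich aryl ketone reduces slowly enough for uncatalysed borane reduction to compete.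
Fallback, from 14 back to 15: reduction with NaBH4 in MeOH at low temperature (Felkin–Anh control only), chromatographic separation of 15 from its C4a epimer, the (R)-carbinol F5, and return of F5 to 14 by oxidation with MnO2 for another pass.

## Further compounds

F1 | step 7 | (2R,3S,4S,5S)-3-[(tert-butyldiphenylsilyloxy)methyl]-4-(4-methoxyphenyl)-2-[4-(triisopropylsilyloxy)phenyl]tetrahydro-2H-pyran-4,5-diol | COc1ccc([C@]2(O)[C@@H](O)CO[C@@H](c3ccc(O[Si](C(C)C)(C(C)C)C(C)C)cc3)[C@@H]2CO[Si](c4ccccc4)(c5ccccc5)C(C)(C)C)cc1
F2 | step 7 | 5-O-methanesulfonate of F1, (2R,3S,4S,5S) | COc1ccc([C@]2(O)[C@@H](OS(C)(=O)=O)CO[C@@H](c3ccc(O[Si](C(C)C)(C(C)C)C(C)C)cc3)[C@@H]2CO[Si](c4ccccc4)(c5ccccc5)C(C)(C)C)cc1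
F3 | step 3 | (R)-trimethyl{[2-(4-(triisopropylsilyloxy)phenyl)-2H-pyran-4-yl]oxy}silane | C[Si](C)(C)OC1=C[C@H](c2ccc(O[Si](C(C)C)(C(C)C)C(C)C)cc2)OC=C1
F4 | step 5 | (2R,3S)-3-[(tert-butyldiphenylsilyloxy)methyl]-4-(4-methoxyphenyl)-2-[4-(triisopropylsilyloxy)phenyl]-3,4-dihydro-2H-pyran-4-ol (either configuration at the carbinol carbon) | COc1ccc(C2(O)C=CO[C@@H](c3ccc(O[Si](C(C)C)(C(C)C)C(C)C)cc3)[C@@H]2CO[Si](c4ccccc4)(c5ccccc5)C(C)(C)C)cc1
F5 | step 8 | (R)-{(3R,4S,5R)-4-[(tert-butyldiphenylsilyloxy)methyl]-5-[4-(triisopropylsilyloxy)phenyl]tetrahydrofuran-3-yl}(4-methoxyphenyl)methanol | COc1ccc([C@H](O)[C@H]2CO[C@@H](c3ccc(O[Si](C(C)C)(C(C)C)C(C)C)cc3)[C@@H]2CO[Si](c4ccccc4)(c5ccccc5)C(C)(C)C)cc1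
A1 | alternative 1 | (2S,3E)-2-{(R)-hydroxy[4-(triisopropylsilyloxy)phenyl]methyl}-4-(4-methoxyphenyl)but-3-en-1-yl acetate | COc1ccc(/C=C/[C@@H](COC(C)=O)[C@@H](O)c2ccc(O[Si](C(C)C)(C(C)C)C(C)C)cc2)cc1
A2 | alternative 1 | formaldehyde | C=O
A3 | alternative 1 | [(2R,3S,4R)-4-[(S)-acetoxy(4-methoxyphenyl)methyl]-2-[4-(triisopropylsilyloxy)phenyl]tetrahydrofuran-3-yl]methyl acetate | COc1ccc([C@@H](OC(C)=O)[C@H]2CO[C@@H](c3ccc(O[Si](C(C)C)(C(C)C)C(C)C)cc3)[C@@H]2COC(C)=O)cc1
A4 | alternative 2 | tert-butyl (3R,4S)-4-(tert-butyldimethylsilyloxy)-2-diazo-4-(4-methoxyphenyl)-3-{[4-(triisopropylsilyloxy)benzyloxy]methyl}butanoate | COc1ccc([C@@H](O[Si](C)(C)C(C)(C)C)[C@@H](COCc2ccc(O[Si](C(C)C)(C(C)C)C(C)C)cc2)C(=[N+]=[N-])C(=O)OC(C)(C)C)cc1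
A5 | alternative 2 | tert-butyl (2R,3R,4R)-4-[(S)-(tert-butyldimethylsilyloxy)(4-methoxyphenyl)methyl]-2-[4-(triisopropylsilyloxy)phenyl]tetrahydrofuran-3-carboxylate (all-trans) | COc1ccc([C@@H](O[Si](C)(C)C(C)(C)C)[C@H]2CO[C@@H](c3ccc(O[Si](C(C)C)(C(C)C)C(C)C)cc3)[C@@H]2C(=O)OC(C)(C)C)cc1
A6 | alternative 3 | (S)-[(R)-oxiran-2-yl][4-(triisopropylsilyloxy)phenyl]methanol | O[C@@H](c1ccc(O[Si](C(C)C)(C(C)C)C(C)C)cc1)[C@H]2CO2
A7 | alternative 3 | 1-(4-methoxyphenyl)prop-2-en-1-one | C=CC(=O)c1ccc(OC)cc1
A8 | alternative 3 | 1-(4-methoxyphenyl)-3-{(S)-[(R)-oxiran-2-yl][4-(triisopropylsilyloxy)phenyl]methoxy}propan-1-one | COc1ccc(C(=O)CCO[C@@H](c2ccc(O[Si](C(C)C)(C(C)C)C(C)C)cc2)[C@H]3CO3)cc1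
A9 | alternative 3 | [(2R,3S,4R)-4-(4-methoxybenzoyl)-2-[4-(triisopropylsilyloxy)phenyl]tetrahydrofuran-3-yl]methyl acetate (all-trans) | COc1ccc(C(=O)[C@H]2CO[C@@H](c3ccc(O[Si](C(C)C)(C(C)C)C(C)C)cc3)[C@@H]2COC(C)=O)cc1
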